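## Retrosynthetic overview
1. Target 10 is cut at the C8–CH2 bond. This gives (2S)-6-prenylpinocembrin 5, in which only C8 is free, and o-quinone methide 9. Compound 9 is released from Mannich base 8 of methylphloracetophenone 6, which has only one free ring carbon.
2. The C6–prenyl bond of 5 comes from an aromatic [3,3] Claisen rearrangement of the 7-O-(1,1-dimethylallyl) ether 3.
3. Ether 3 comes from (2S)-pinocembrin 1 by Pd(0) O-tert-prenylation. The only stereocentre, C2 (S), is bought with 1 and never touched.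
4. No ring is built. The chromanone and both phloroglucinol rings arrive intact with 1 and 6.

Assumption: natural-source (2S)-(−)-pinocembrin (single enantiomer, ee checked by chiral HPLC), 2',4',6'-trihydroxy-3'-methylacetophenone and tert-butyl (2-methylbut-3-en-2-yl) carbonate are taken as catalogue items.

## Route

Step 1
Reactants: 1 (2S)-pinocembrin; 2 tert-butyl (2-methylbut-3-en-2-yl) carbonate
Product: 3 (2S)-5-hydroxy-7-[(2-methylbut-3-en-2-yl)oxy]-2-phenylchroman-4-one
Conditions: 2 (1.2 equiv), Pd(PPh3)4 (5 mol %), THF, 0–5 °C, 2 h; short Et3N-washed SiO2 plug to remove Pd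
Reagents that add atoms: tert-butyl (2-methylbut-3-en-2-yl) carbonate, C=CC(C)(C)OC(=O)OC(C)(C)C
Why: In this decarboxylative Tsuji–Trost O-allylation the π-prenyl-Pd cation is attacked kinetically at its tertiary terminus by the more acidic, non-chelated 7-phenoxide (the 5-OH is tied up in its hydrogen bond to C4=O), and with no external base present the C2 stereocentre cannot epimerise through chalcone ring-opening.

Step 2
Reactants: 3 (2S)-5-hydroxy-7-[(2-methylbut-3-en-2-yl)oxy]-2-phenylchroman-4-one
Product: 5 (2S)-5,7-dihydroxy-6-(3-methylbut-2-enyl)-2-phenylchroman-4-one (6-prenylpinocembrin), via (2S)-5-hydroxy-6-(3-methylbut-2-enyl)-2-phenyl-2,3-dihydrochromene-4,7(6H)-dione 4 (not isolated)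
Conditions: degassed PhMe (0.05 M), 110 °C, sealed tube, 4 h; SiO2 chromatography
Reagents that add atoms: none
Why: The aromatic Claisen [3,3]-sigmatropic rearrangement, accelerated by the gem-dimethyl group, turns the tertiary ether into a normal prenyl group on carbon; attack at C6 keeps the C4a=C5(OH)···O=C4 chelate intact in dienone 4 and should therefore be preferred over C8 (the minor 8-prenyl isomer is removed by chromatography), enolisation erases the transient C6 centre of 4, and C2 is untouched under neutral aprotic heating.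

Step 3
Reactants: 6 2',4',6'-trihydroxy-3'-methylacetophenone; 7 bis(dimethylamino)methane
Product: 8 1-{3-[(dimethylamino)methyl]-2,4,6-trihydroxy-5-methylphenyl}ethanone
Conditions: 6 added slowly to 7 (2 equiv), THF, 0 °C → rt, 2 h; evaporate cold, triturate with Et2O, use promptly
Reagents that add atoms: bis(dimethylamino)methane, CN(C)CN(C)C
Why: This Mannich aminomethylation acts on a very electron-rich acylphloroglucinol with a single free ring carbon, so only one regioisomer can form, inverse addition to excess aminal keeps free 6 scarce and suppresses the symmetrical methylene-bis dimer, and no stereocentre is involved.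

Step 4
Reactants: 5 (2S)-6-prenylpinocembrin; 8 1-{3-[(dimethylamino)methyl]-2,4,6-trihydroxy-5-methylphenyl}ethanone
Product: 10 (2S)-8-(3-acetyl-2,4,6-trihydroxy-5-methylbenzyl)-5,7-dihydroxy-6-(3-methylbut-2-enyl)-2-phenylchroman-4-one, via 4-acetyl-3,5-dihydroxy-2-methyl-6-methylidenecyclohexa-2,4-dien-1-one 9 (not isolated)
Conditions: 8 (1.2 equiv, added over 2 h), AcOH (3 equiv), 1,4-dioxane, 60 °C, Ar
Reagents that add atoms: none
Why: Loss of dimethylamine from the o-hydroxybenzylamine gives o-quinone methide 9, which takes up C8 of 5 (its only unsubstituted nucleophilic carbon) in a Friedel–Crafts-type Michael addition followed by re-aromatisation; acetic acid traps the amine so that neither flavanone–chalcone racemisation at C2 nor retro-Michael scrambling of the bridge sets in, and no new stereocentre is formed.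

## Compound list
1 | (2S)-pinocembrin, (2S)-5,7-dihydroxy-2-phenylchroman-4-one | Oc1cc(O)c2c(c1)O[C@H](c1ccccc1)CC2=O | starting material
2 | tert-butyl (2-methylbut-3-en-2-yl) carbonate | C=CC(C)(C)OC(=O)OC(C)(C)C | starting material
3 | (2S)-5-hydroxy-7-[(2-methylbut-3-en-2-yl)oxy]-2-phenylchroman-4-one | C=CC(C)(C)Oc1cc(O)c2c(c1)O[C@H](c1ccccc1)CC2=O | intermediate
4 | (2S)-5-hydroxy-6-(3-methylbut-2-enyl)-2-phenyl-2,3-dihydrochromene-4,7(6H)-dione (C6 epimers, transient) | CC(C)=CCC1C(=O)C=C2O[C@H](c3ccccc3)CC(=O)C2=C1O | intermediate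
5 | (2S)-5,7-dihydroxy-6-(3-methylbut-2-enyl)-2-phenylchroman-4-one | CC(C)=CCc1c(O)cc2O[C@H](c3ccccc3)CC(=O)c2c1O | intermediate
6 | 2',4',6'-trihydroxy-3'-methylacetophenone | CC(=O)c1c(O)cc(O)c(C)c1O | starting material
7 | bis(dimethylamino)methane | CN(C)CN(C)C | starting material
8 | 1-{3-[(dimethylamino)methyl]-2,4,6-trihydroxy-5-methylphenyl}ethanone | CC(=O)c1c(O)c(C)c(O)c(CN(C)C)c1O | intermediate
9 | 4-acetyl-3,5-dihydroxy-2-methyl-6-methylidenecyclohexa-2,4-dien-1-one | C=C1C(=O)C(C)=C(O)C(C(C)=O)=C1O | intermediate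
10 | (2S)-8-(3-acetyl-2,4,6-trihydroxy-5-methylbenzyl)-5,7-dihydroxy-6-(3-methylbut-2-enyl)-2-phenylchroman-4-one | CC(=O)c1c(O)c(C)c(O)c(Cc2c(O)c(CC=C(C)C)c(O)c3c2O[C@H](c2ccccc2)CC3=O)c1O | target

## Step count and risks
Total steps: 4. Longest linear sequence: 3 (1 → 3 → 5 → 10).

**Step 2.** The risks are C6 versus C8 selectivity and loss of isoprene back to 1. The fallback sets out from 1 and comes back at 5, and it moves the rearrangement to O5, whose only open ortho carbon is C6.
- Acetylate only the non-chelated 7-OH (Ac2O, pyridine, 0 °C) to give (2S)-7-O-acetylpinocembrin F2.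
- Etherify the chelated 5-OH with allyl alcohol under Mitsunobu conditions (PPh3, DIAD, THF) to give (2S)-7-acetoxy-5-allyloxy-2-phenylchroman-4-one F3.
- Rearrange with achiral Eu(fod)3 (10 mol %, CHCl3, 60 °C). This passes through the 6-allyl cyclohexadienone F4 to (2S)-7-acetoxy-6-allyl-5-hydroxy-2-phenylchroman-4-one F5.
- Cross-metathesise with 2-methylbut-2-ene (Grubbs II, CH2Cl2, 40 °C) to give (2S)-7-acetoxy-5-hydroxy-6-(3-methylbut-2-enyl)-2-phenylchroman-4-one F6.
- Methanolyse the acetate (cat. K2CO3, MeOH, 0 °C) to give 5.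

**Step 4.** The risks are self-exchange of 8 to the symmetrical dimer, hetero-Diels–Alder capture of 9 by the prenyl alkene, bridge scrambling, and erosion of ee. The fallback sets out from 5 and comes back at 10, with the roles of the two halves reversed.
- Aminomethylate 5 at its only free carbon with 7 (dioxane, rt) to give (2S)-8-[(dimethylamino)methyl]-5,7-dihydroxy-6-(3-methylbut-2-enyl)-2-phenylchroman-4-one F7.
- Warm F7 with 6 (1.5 equiv) in AcOH-buffered dioxane. The flavanone-derived o-quinone methide F8 is then trapped by the single free carbon of the more nucleophilic 6, which gives 10.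

**Step 1.** The risks are formation of the linear prenyl ether or C-allylation instead of the tertiary ether, and the thermal and acid lability of 3. The fallback sets out from 1 and comes back at 3, and it builds the tertiary C–O bond without a π-allyl species.
- Run a copper-catalysed propargylation with 3-chloro-3-methylbut-1-yne (K2CO3, cat. CuI, acetone, 40 °C, ee monitored) to give (2S)-5-hydroxy-7-[(2-methylbut-3-yn-2-yl)oxy]-2-phenylchroman-4-one F1.
- Semi-hydrogenate F1 (H2, Lindlar catalyst, quinoline, EtOAc, rt) to give 3.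

## Further compounds
F1 | step 1 | (2S)-5-hydroxy-7-[(2-methylbut-3-yn-2-yl)oxy]-2-phenylchroman-4-one | C#CC(C)(C)Oc1cc(O)c2c(c1)O[C@H](c1ccccc1)CC2=O
F2 | step 2 | (2S)-7-O-acetylpinocembrin | CC(=O)Oc1cc(O)c2c(c1)O[C@H](c1ccccc1)CC2=O
F3 | step 2 | (2S)-7-acetoxy-5-allyloxy-2-phenylchroman-4-one | CC(=O)Oc1cc(OCC=C)c2c(c1)O[C@H](c1ccccc1)CC2=O
F4 | step 2 | 6-allyl cyclohexadienone, (2S)-7-acetoxy-6-allyl-2-phenyl-2,3-dihydrochromene-4,5(6H)-dione (C6 epimers, transient) | C=CCC1C(=O)C2=C(C=C1OC(C)=O)O[C@H](c1ccccc1)CC2=O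
F5 | step 2 | (2S)-7-acetoxy-6-allyl-5-hydroxy-2-phenylchroman-4-one | C=CCc1c(OC(C)=O)cc2O[C@H](c3ccccc3)CC(=O)c2c1O
F6 | step 2 | (2S)-7-acetoxy-5-hydroxy-6-(3-methylbut-2-enyl)-2-phenylchroman-4-one | CC(C)=CCc1c(OC(C)=O)cc2O[C@H](c3ccccc3)CC(=O)c2c1O
F7 | step 4 | (2S)-8-[(dimethylamino)methyl]-5,7-dihydroxy-6-(3-methylbut-2-enyl)-2-phenylchroman-4-one | CC(C)=CCc1c(O)c(CN(C)C)c2O[C@H](c3ccccc3)CC(=O)c2c1O
F8 | step 4 | flavanone-derived o-quinone methide, (2S)-5-hydroxy-6-(3-methylbut-2-enyl)-8-methylidene-2-phenyl-2,3-dihydrochromene-4,7(8H)-dione | CC(C)=CCC1=C(O)C2=C(O[C@H](c3ccccc3)CC2=O)C(=C)C1=O
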